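Two questions are asked of a row of flasks that differ in the coupling partner charged: how much target stands at the end, and what shape the row takes.

| setting | Tuesday's | Sunday's | zeta | alpha | delta | gamma |
|---|---|---|---|---|---|---|
| starting material | 10 mM | 10 mM | 10 mM | 10 mM | 10 mM | 10 mM |
| coupling partner | 18 mM | 130 mM | 12.0 mM | 25.0 mM | 50.0 mM | 100 mM |
| initiator | 1.5 mM | 1.5 mM | 1.5 mM | 1.5 mM | 1.5 mM | 1.5 mM |
| remark | run made earlier | run made earlier |  |  |  |  |
| time |  |  | 2.5 min | 2.5 min | 2.5 min | 2.5 min |

| run | time / s | target / % | starting material / % |
|---|---|---|---|
| Tuesday's | 10.0 | 4.7 | 95.0 |
| Tuesday's | 25.0 | 12.3 | 88.1 |
| Tuesday's | 50.0 | 23.0 | 76.3 |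
| Tuesday's | 80.0 | 33.7 | 63.1 |
| Sunday's | 20.0 | 17.8 | 80.2 |
| Sunday's | 40.0 | 29.4 | 64.5 |
| Sunday's | 60.0 | 36.1 | 52.4 |
| Sunday's | 80.0 | 39.9 | 42.9 |

(readings scatter by 1 percentage point)

- amount of target at the end, in percent of the starting material charged for zeta, alpha, delta, gamma, in this order
- the shape of the row from first to last (hardly changes / rises, then falls / falls all the way / rises all the way / falls, then rises)

- the analysis behind the earlier runs scatters by 1 percentage point, standard deviation
- "hardly changes" means that all values lie within two and a half points (for a concentration: within two and a half percent of the largest)

Two chemists read the earlier runs differently, and they argue over one gap: the part of the charge that is neither target nor starting material at the last reading. The first chemist points to Tuesday's run, where the gap is 3.20% beside 33.7% of target. She calls the loss a small correction. Sunday's run has 42.9% of starting material left, against 63.1% on Tuesday, so she expects more partner to give more target, with the row rising to the end. The second chemist points to Sunday's gap of 17.2% and expects the loss to overtake formation.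

My own reckoning takes the gap as target lost in a step with partner. Sunday's curve encloses an area equal to the full charge standing as target for 20.6 s. The gap, divided by that area and by the partner charged, gives the loss constant, the share of target lost per second per unit of partner: 0.0641 /M/s. With partner taken at its charge the loss is pseudo-first-order, and its half-life is ln(2) over the constant times the partner. For gamma that is 1.80 min, shorter than the 2.5 min of the run. For zeta it is 15.0 min, longer than the run. So I expect a row that rises and then falls, though I put no numbers on it.

The second chemist's forecast gives numbers: 38%, 48%, 51% and 45%, shape rises, then falls, on the ground that “Overreaction therefore gains on formation as partner rises”.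

The flasks give 40.1%, 60.9%, 60.4% and 47.2%, shape rises, then falls. The second chemist has the shape, though alpha stands 13 percentage points above the forecast.

    initiator → 2 initiating radical (k = 2.41 × 10⁻⁴ /s)
    starting material + initiating radical ⇌ chain carrier (K = 2.00 × 10⁵ /M, k = 56500 /M/s)
    coupling partner + chain carrier → target + initiating radical (k = 48700 /M/s)
    2 chain carrier → ended chains A (k = 8.80 × 10⁷ /M/s)
    2 initiating radical → ended chains B (k = 1.00 × 10⁷ /M/s)
    coupling partner + target → over-reaction product (k = 0.0633 /M/s)

Over-reaction is a part of the explanation of the fall: from alpha to gamma target changes by −14 points, but with the step from coupling partner and target to over-reaction product struck out it changes by 11 points. The loss constant, times gamma's partner charge and the area under its target curve from the halfway and end values, gives 31.6%, and gamma holds 31.8% of over-reaction product. For zeta the same product gives 2.48%, and zeta holds 1.88%. Zeta, below the turn at 34 mM, is the first chemist's region: its over-reaction product stays far below its 40.1% of target, with 57.1% of the starting material unreacted.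

The readings were generated by integration from invented constants.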